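The last reading of the earlier runs stands at 8.00 min, one interval before the end asked for, so the meeting first set out the flasks and what had been read.

in all of them: substrate 0.028 M
- zeta: enzyme 0.84 µM (in portions, 3); run made earlier; portions every 4.0 min
- alpha: enzyme 1.8 µM (in portions, 3); run made earlier; portions every 4.0 min
- south: enzyme 1.0 µM (in portions, 3); the portions of enzyme follow each other after 4.0 min, the first at the start; time 12 min
- west: enzyme 1.5 µM (in portions, 3); the portions of enzyme follow each other after 4.0 min, the first at the start; time 12 min
- east: enzyme 2.5 µM (in portions, 3); the portions of enzyme follow each other after 4.0 min, the first at the start; time 12 min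

| run | time / min | target / % | substrate / % |
|---|---|---|---|
| zeta | 0.667 | 1.5 | 98.3 |
| zeta | 1.33 | 1.8 | 97.5 |
| zeta | 2.50 | 3.3 | 95.0 |
| zeta | 4.00 | 4.7 | 92.0 |
| zeta | 8.00 | 9.8 | 78.8 |
| alpha | 0.667 | 2.8 | 97.0 |
| alpha | 1.33 | 5.1 | 94.1 |
| alpha | 2.50 | 8.0 | 89.5 |
| alpha | 4.00 | 9.9 | 84.1 |
| alpha | 8.00 | 17.3 | 61.1 |

(standard deviation of a reading: 0.3 percentage points)

- what may be going on: substrate + enzyme -> target + enzyme; target -> over-reaction product
- "hardly changes" means that all values lie within two and a half points (for a concentration: within two and a half percent of the largest)

- amount of target at the end, in percent of the substrate charged for south, west, east, in this order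
- how that number moves from the first to the last of them (hardly changes / falls all the way / rises all the way / rises, then falls / falls, then rises)

The first chemist said that whatever is missing from substrate plus target must be over-reaction product. Between 4.00 min and 8.00 min she divided the mean target, times the interval, by the gain in that missing part. She reported 3.58 min for zeta and 3.49 min for alpha, though alpha holds twice the enzyme. The meeting took the mean of these readings, 3.53 min, as the lifetime of target, the mean time target survives before it goes on.

The second chemist argued that target then heads, from below or from above, for a balance level (a quasi-steady state): substrate lost per minute times that lifetime. For alpha's last interval this gives 20.3%, above the reading of 17.3%. She therefore went round once more. Alpha entered the interval at 9.9%, and the gap to the balance level shrinks by the factor exp(−interval/lifetime), here 0.322, which gives 17.0%. The first chemist noted that the interval is longer than the lifetime, so in this reckoning target at the end of an interval carries that interval's balance level with weight 0.678 and the target it started from with weight 0.322. No number was minuted for the end, since substrate loss after the third portion had not been read.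

The forecast gave 14.3%, 18% and 21.4%, a row that rises all the way: “Target is still rising with dose, though flattening”.

The flasks give 13.9%, 15.7% and 16.2%, a row that hardly changes.

    substrate + enzyme → target + enzyme, rate k1*[substrate]^3*[enzyme]/(1 + ([substrate]/Kh1)^3) (22.0 mM, k = 4.80 × 10⁶ L³ mol⁻³ s⁻¹)
    target → over-reaction product (k = 0.260 min⁻¹)

In east, the substrate lost between 8.00 min and 12.0 min puts the balance level at 14.3%, under the 19.5% of target standing at the start of that interval, and the second round gives 16.0% against 16.2%. For south, the same two rounds give 14.5%, then 13.5%, against 13.9%. East's target is held down mainly by the reaction of target to over-reaction product: the east run without that step ends at 63.3% of target, not 16.2%.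

All runs come from a simulation for substances that don't exist; the scatter is artificial.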